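**Retrosynthetic overview**

- The last step opens the 10,11-acetonide. Before it, the C1–O aryl ether is made by Mitsunobu reaction of 5,7-dihydroxycoumarin with an allylic diol.
- Key disconnection C8–C9: a light-driven nickel / hydrogen-atom-transfer coupling joins the α-C–H bond of a chiral dioxolanyl methanol to an (E)-allylic carbonate. C9 is set by the neighbouring C10.
- The allylic carbonate comes from geranyl acetate by SeO2 oxidation of the (E)-methyl group and reaction with ClCO2Me.
- The chiral alcohol comes from methyl (S)-glycerate acetonide (L-serine pool, supplies C10) by MeMgBr addition and acetonide migration.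
- Rings: the coumarin bicycle is bought intact. The only ring made is the temporary 2,2,5,5-tetramethyl-1,3-dioxolane (step 2), opened in step 7.

Assumption: chain locants run C1 (ether CH2) to C11 (carbinol carbon); the target is the (9S,10S)-anti (erythro) triol; the (S)-glycerate ester 1 and (2E)-geranyl acetate are catalogue chemicals.

Abbreviations: dF(CF3)ppy = cyclometalated 2-(2,4-difluorophenyl)-5-(trifluoromethyl)pyridine; dtbbpy = 4,4'-di-tert-butyl-2,2'-bipyridine; dme = 1,2-dimethoxyethane; DIAD = diisopropyl azodicarboxylate; PPTS = pyridinium p-toluenesulfonate.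

**Route**

Step 1
Reactants: 1 methyl (4S)-2,2-dimethyl-1,3-dioxolane-4-carboxylate
Product: 3 2-[(4S)-2,2-dimethyl-1,3-dioxolan-4-yl]propan-2-ol, via methyl ketone 2 (not isolated)
Conditions: MeMgBr (2.5 equiv), THF, 0 to 20 °C; aq NH4Cl
Reagents that add atoms: methylmagnesium bromide, C[Mg]Br
Why: Double Grignard addition to the ester through the ketone; the α-alkoxy stereocentre (later C10) is bought with 1 and is not touched at 0 °C.

Step 2
Reactants: 3 2-[(4S)-2,2-dimethyl-1,3-dioxolan-4-yl]propan-2-ol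
Product: 4 [(4S)-2,2,5,5-tetramethyl-1,3-dioxolan-4-yl]methanol
Conditions: p-TsOH·H2O (5 mol%), CH2Cl2, 20 °C; Et3N
Reagents that add atoms: none
Why: Acid-catalysed acetonide migration under thermodynamic control to the more substituted dioxolane frees the primary alcohol; no bond to the stereocentre is broken, and unchanged 3 is recycled.

Step 3
Reactants: 5 geranyl acetate, (2E)-3,7-dimethylocta-2,6-dien-1-yl acetate
Product: 7 (2E,6E)-8-hydroxy-3,7-dimethylocta-2,6-dien-1-yl acetate, via enal 6 (not isolated)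
Conditions: SeO2 (0.4 equiv), t-BuOOH (3 equiv), salicylic acid (10 mol%), CH2Cl2, 20 °C; then NaBH4, MeOH, 0 °C
Reagents that add atoms: tert-butyl hydroperoxide, CC(C)(C)OO (oxygen atom, relayed by catalytic selenium dioxide, O=[Se]=O)
Why: Riley allylic oxidation (ene reaction then [2,3]-sigmatropic shift) selects the (E)-methyl group of the electron-richer terminal olefin; NaBH4 returns over-oxidised enal 6 to 7.

Step 4
Reactants: 7 (2E,6E)-8-hydroxy-3,7-dimethylocta-2,6-dien-1-yl acetate
Product: 8 (2E,6E)-8-[(methoxycarbonyl)oxy]-3,7-dimethylocta-2,6-dien-1-yl acetate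
Conditions: ClCO2Me, pyridine, DMAP (5 mol%), CH2Cl2, 0 °C
Reagents that add atoms: methyl chloroformate, COC(=O)Cl
Why: Simple O-acylation of the primary allylic alcohol gives a carbonate that ionises at nickel much faster than the C1 acetate.

Step 5
Reactants: 4 [(4S)-2,2,5,5-tetramethyl-1,3-dioxolan-4-yl]methanol; 8 (2E,6E)-8-[(methoxycarbonyl)oxy]-3,7-dimethylocta-2,6-dien-1-yl acetate
Product: 10 (2E,6E,9S)-3,7-dimethyl-9-[(4S)-2,2,5,5-tetramethyl-1,3-dioxolan-4-yl]nona-2,6-diene-1,9-diol, via coupled acetate 9 (not isolated)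
Conditions: 4 (2 equiv), [Ir(dF(CF3)ppy)2(dtbbpy)]PF6 (1 mol%), NiBr2(dme) (5 mol%), dtbbpy (6 mol%), quinuclidine (20 mol%), ZnCl2 (1 equiv), DMSO, 450 nm LEDs, 25 °C; then K2CO3 (0.3 equiv), MeOH, 25 °C
Reagents that add atoms: none
Why: Proposed new method: a redox-neutral α-C–H allylation of a free alcohol by triple catalysis, in which the excited iridium complex oxidises quinuclidine to its radical cation, which abstracts the hydridic α-hydrogen of the zinc alkoxide of 4 (the ring C–H is shielded by the gem-dimethyl carbon and the allylic or α-acyloxy C–H bonds of 8 are less hydridic); zerovalent nickel–dtbbpy ionises the methyl carbonate of 8 irreversibly (loss of CO2) to a syn-allyl divalent nickel methoxide whose methoxide is the internal base; the C9 radical is captured to a trivalent nickel alkyl–allyl species that reductively eliminates at the unsubstituted allyl terminus, so the C8–C9 bond forms without allylic transposition and with the 6E geometry kept, and the reduced iridium complex returns monovalent nickel to zerovalent nickel; C9 is set by the chiral-pool centre C10, since bond formation anti to the C10–O bond and the quaternary C11 (Felkin–Anh-type, zinc being solvated by DMSO and not chelated) gives the 9,10-anti (9S) isomer; K2CO3/MeOH then removes the acetate in the same flask; closest known reaction types are the nickel/photoredox/quinuclidine α-arylation of alcohols through zinc alkoxides and the nickel-catalysed linear-selective coupling of allylic carbonates with alkyl radicals.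

Step 6
Reactants: 10 (2E,6E,9S)-3,7-dimethyl-9-[(4S)-2,2,5,5-tetramethyl-1,3-dioxolan-4-yl]nona-2,6-diene-1,9-diol; 11 5,7-dihydroxy-2H-chromen-2-one
Product: 12 5-hydroxy-7-{[(2E,6E,9S)-9-hydroxy-3,7-dimethyl-9-[(4S)-2,2,5,5-tetramethyl-1,3-dioxolan-4-yl]nona-2,6-dien-1-yl]oxy}-2H-chromen-2-one
Conditions: 11 (1.2 equiv), PPh3, DIAD, THF, 0 to 20 °C
Reagents that add atoms: none
Why: Mitsunobu etherification (SN2 at the primary allylic alkoxyphosphonium) by the more acidic 7-OH, which is para-conjugated to the pyranone and less hindered than the peri 5-OH; the hindered secondary C9–OH does not react.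

Step 7
Reactants: 12 5-hydroxy-7-{[(2E,6E,9S)-9-hydroxy-3,7-dimethyl-9-[(4S)-2,2,5,5-tetramethyl-1,3-dioxolan-4-yl]nona-2,6-dien-1-yl]oxy}-2H-chromen-2-one
Product: 13 5-hydroxy-7-{[(2E,6E,9S,10S)-9,10,11-trihydroxy-3,7,11-trimethyldodeca-2,6-dien-1-yl]oxy}-2H-chromen-2-one (CNP0174708.2)
Conditions: PPTS (0.3 equiv), MeOH, 45 °C
Reagents that add atoms: none
Why: Mild acid-catalysed transketalisation to methanol opens the dioxolane without touching the aryl geranyl ether, the olefins or either stereocentre.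

**Compound list**

1 | methyl (4S)-2,2-dimethyl-1,3-dioxolane-4-carboxylate | COC(=O)[C@@H]1COC(C)(C)O1 | starting material
2 | 1-[(4S)-2,2-dimethyl-1,3-dioxolan-4-yl]ethan-1-one | CC(=O)[C@@H]1COC(C)(C)O1 | intermediate
3 | 2-[(4S)-2,2-dimethyl-1,3-dioxolan-4-yl]propan-2-ol | CC(C)(O)[C@@H]1COC(C)(C)O1 | intermediate
4 | [(4S)-2,2,5,5-tetramethyl-1,3-dioxolan-4-yl]methanol | OC[C@@H]1OC(C)(C)OC1(C)C | intermediate
5 | geranyl acetate, (2E)-3,7-dimethylocta-2,6-dien-1-yl acetate | C/C(=C\COC(C)=O)CCC=C(C)C | starting material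
6 | (2E,6E)-3,7-dimethyl-8-oxoocta-2,6-dien-1-yl acetate | C/C(=C\COC(C)=O)CC/C=C(\C)C=O | intermediate
7 | (2E,6E)-8-hydroxy-3,7-dimethylocta-2,6-dien-1-yl acetate | C/C(=C\COC(C)=O)CC/C=C(\C)CO | intermediate
8 | (2E,6E)-8-[(methoxycarbonyl)oxy]-3,7-dimethylocta-2,6-dien-1-yl acetate | C/C(=C\COC(C)=O)CC/C=C(\C)COC(=O)OC | intermediate
9 | (2E,6E,9S)-9-hydroxy-3,7-dimethyl-9-[(4S)-2,2,5,5-tetramethyl-1,3-dioxolan-4-yl]nona-2,6-dien-1-yl acetate | C/C(=C\COC(C)=O)CC/C=C(\C)C[C@H](O)[C@@H]1OC(C)(C)OC1(C)C | intermediate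
10 | (2E,6E,9S)-3,7-dimethyl-9-[(4S)-2,2,5,5-tetramethyl-1,3-dioxolan-4-yl]nona-2,6-diene-1,9-diol | C/C(=C\CO)CC/C=C(\C)C[C@H](O)[C@@H]1OC(C)(C)OC1(C)C | intermediate
11 | 5,7-dihydroxy-2H-chromen-2-one (5,7-dihydroxycoumarin) | O=c1ccc2c(O)cc(O)cc2o1 | starting material
12 | 5-hydroxy-7-{[(2E,6E,9S)-9-hydroxy-3,7-dimethyl-9-[(4S)-2,2,5,5-tetramethyl-1,3-dioxolan-4-yl]nona-2,6-dien-1-yl]oxy}-2H-chromen-2-one | C/C(=C\COc1cc(O)c2ccc(=O)oc2c1)CC/C=C(\C)C[C@H](O)[C@@H]1OC(C)(C)OC1(C)C | intermediate
13 | 5-hydroxy-7-{[(2E,6E,9S,10S)-9,10,11-trihydroxy-3,7,11-trimethyldodeca-2,6-dien-1-yl]oxy}-2H-chromen-2-one | C/C(=C\COc1cc(O)c2ccc(=O)oc2c1)CC/C=C(\C)C[C@H](O)[C@H](O)C(C)(C)O | target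

**Step count and risks**

Total step count: 7 (steps 1, 3 and 5 each run two operations in one flask).
Longest linear sequence: 5 steps (5 → 7 → 8 → 10 → 12 → 13; the branch from 1 is equally long).

The three steps most likely to fail:

Step 5 (the proposed new method). The risks are hydrogen abstraction from the wrong C–H bonds, O-allylation of the alkoxide, ionisation of the C1 acetate once the carbonate is used up, and only moderate 9,10-anti selectivity; the minor (9R) isomer would be removed by chromatography of 10. The fallback uses known chemistry (barium-mediated α-selective carbonyl allylation), sets out from 4 and 7 and comes back at 10. Alcohol 4 is oxidised with TEMPO/PhI(OAc)2 to (4R)-2,2,5,5-tetramethyl-1,3-dioxolane-4-carbaldehyde F1. Alcohol 7 is turned with MsCl, LiCl and collidine in DMF into (2E,6E)-8-chloro-3,7-dimethylocta-2,6-dien-1-yl acetate F2. The acetate is cleaved with i-Bu2AlH at −78 °C to (2E,6E)-8-chloro-3,7-dimethylocta-2,6-dien-1-ol F3, which is silylated with TBSCl and imidazole to tert-butyl{[(2E,6E)-8-chloro-3,7-dimethylocta-2,6-dien-1-yl]oxy}dimethylsilane F4. F4 is converted at −78 °C with activated barium (from BaI2 and lithium biphenylide) into the allylbarium reagent, which adds to F1 at its α-carbon with retention of the olefin geometry and Felkin–Anh control. This gives (1S,3E,7E)-9-[(tert-butyldimethylsilyl)oxy]-3,7-dimethyl-1-[(4S)-2,2,5,5-tetramethyl-1,3-dioxolan-4-yl]nona-3,7-dien-1-ol F5, and n-Bu4NF then gives 10.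

Step 6. The risks are partial alkylation of the 5-OH and double etherification. The fallback fixes the regiochemistry by symmetry and builds the pyranone last; it sets out from 10 and comes back at 12. Mitsunobu reaction of 10 with 2,4,6-trihydroxybenzaldehyde, whose 4-OH is the only phenol not hydrogen-bonded to the aldehyde, gives 2,6-dihydroxy-4-{[(2E,6E,9S)-9-hydroxy-3,7-dimethyl-9-[(4S)-2,2,5,5-tetramethyl-1,3-dioxolan-4-yl]nona-2,6-dien-1-yl]oxy}benzaldehyde F6. Wittig reaction with Ph3P=CHCO2Et gives ethyl (2E)-3-(2,6-dihydroxy-4-{[(2E,6E,9S)-9-hydroxy-3,7-dimethyl-9-[(4S)-2,2,5,5-tetramethyl-1,3-dioxolan-4-yl]nona-2,6-dien-1-yl]oxy}phenyl)prop-2-enoate F7. E-to-Z isomerisation by triplet sensitisation (fac-Ir(ppy)3, 450 nm) lets either of the two equivalent ortho phenols lactonise, which gives 12.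

Step 7. The risk is acid-induced loss or rearrangement of the aryl geranyl ether while the hindered tetramethyl-dioxolane is opened. The fallback removes the acetonide before the acid-labile ether exists and makes the ether by alkylation; it sets out from 10 and comes back at 13. PPTS in MeOH converts 10 into (2E,6E,9S,10S)-3,7,11-trimethyldodeca-2,6-diene-1,9,10,11-tetrol F8. Corey–Kim chlorination (NCS, Me2S, CH2Cl2, −40 °C), which is selective for the primary allylic alcohol, gives (3S,4S,6E,10E)-12-chloro-2,6,10-trimethyldodeca-6,10-diene-2,3,4-triol F9. Alkylation of 11 with F9 and K2CO3 in acetone gives 13.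

**Further compounds**

F1 | step 5 | (4R)-2,2,5,5-tetramethyl-1,3-dioxolane-4-carbaldehyde | O=C[C@@H]1OC(C)(C)OC1(C)C
F2 | step 5 | (2E,6E)-8-chloro-3,7-dimethylocta-2,6-dien-1-yl acetate | C/C(=C\COC(C)=O)CC/C=C(\C)CCl
F3 | step 5 | (2E,6E)-8-chloro-3,7-dimethylocta-2,6-dien-1-ol | C/C(=C\CO)CC/C=C(\C)CCl
F4 | step 5 | tert-butyl{[(2E,6E)-8-chloro-3,7-dimethylocta-2,6-dien-1-yl]oxy}dimethylsilane | C/C(=C\CO[Si](C)(C)C(C)(C)C)CC/C=C(\C)CCl
F5 | step 5 | (1S,3E,7E)-9-[(tert-butyldimethylsilyl)oxy]-3,7-dimethyl-1-[(4S)-2,2,5,5-tetramethyl-1,3-dioxolan-4-yl]nona-3,7-dien-1-ol | C/C(=C\CO[Si](C)(C)C(C)(C)C)CC/C=C(\C)C[C@H](O)[C@@H]1OC(C)(C)OC1(C)C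
F6 | step 6 | 2,6-dihydroxy-4-{[(2E,6E,9S)-9-hydroxy-3,7-dimethyl-9-[(4S)-2,2,5,5-tetramethyl-1,3-dioxolan-4-yl]nona-2,6-dien-1-yl]oxy}benzaldehyde | C/C(=C\COc1cc(O)c(C=O)c(O)c1)CC/C=C(\C)C[C@H](O)[C@@H]1OC(C)(C)OC1(C)C
F7 | step 6 | ethyl (2E)-3-(2,6-dihydroxy-4-{[(2E,6E,9S)-9-hydroxy-3,7-dimethyl-9-[(4S)-2,2,5,5-tetramethyl-1,3-dioxolan-4-yl]nona-2,6-dien-1-yl]oxy}phenyl)prop-2-enoate | C/C(=C\COc1cc(O)c(/C=C/C(=O)OCC)c(O)c1)CC/C=C(\C)C[C@H](O)[C@@H]1OC(C)(C)OC1(C)C
F8 | step 7 | (2E,6E,9S,10S)-3,7,11-trimethyldodeca-2,6-diene-1,9,10,11-tetrol | C/C(=C\CO)CC/C=C(\C)C[C@H](O)[C@H](O)C(C)(C)O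
F9 | step 7 | (3S,4S,6E,10E)-12-chloro-2,6,10-trimethyldodeca-6,10-diene-2,3,4-triol | C/C(=C\CCl)CC/C=C(\C)C[C@H](O)[C@H](O)C(C)(C)O
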